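Take a closed, stirred vessel at constant volume and temperature, charged with starting material, second substrate and free catalyst under held gas. Partner is absent at the start and has to dissolve from the gas.

| flask | starting material | second substrate | gas | free catalyst | remark | time |
|---|---|---|---|---|---|---|
| south-east | 0.77 M | 0.77 M | 200 mM (held) | 3.5 mM | run made earlier |  |
| south | 0.77 M | 0.77 M | 200 mM (held) | 37 mM | run made earlier |  |
| dawn | 0.77 M | 0.770 M | 200 mM (held) | 6.0 mM |  | 10 h |
| autumn | 0.77 M | 0.770 M | 200 mM (held) | 12 mM |  | 10 h |
| spring | 0.77 M | 0.770 M | 200 mM (held) | 25 mM |  | 10 h |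
| winter | 0.77 M | 0.770 M | 200 mM (held) | 50 mM |  | 10 h |

| run | time / h | target / % | isomer of the product / % | starting material / % |
|---|---|---|---|---|
| south-east | 0.417 | 0.5 | 0.4 | 99.7 |
| south-east | 0.667 | 0.2 | 0.6 | 99.8 |
| south-east | 1.00 | 0.4 | 0 | 100.1 |
| south-east | 1.33 | 0.8 | 0 | 98.9 |
| south-east | 2.00 | 1.0 | 0 | 99.0 |
| south-east | 3.00 | 1.9 | 0.5 | 99.1 |
| south-east | 5.00 | 3.5 | 0 | 97.1 |
| south | 0.250 | 1.4 | 0.1 | 98.5 |
| south | 0.833 | 5.5 | 0.2 | 95.6 |
| south | 1.33 | 7.4 | 0.9 | 92.0 |
| south | 2.00 | 11.1 | 0.2 | 88.3 |
| south | 3.00 | 16.9 | 0 | 82.3 |
| south | 4.00 | 23.0 | 0.9 | 76.7 |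
| south | 5.00 | 30.1 | 0.7 | 70.2 |

(standard deviation of a reading: 0.5 percentage points)

- at the start none of partner is dissolved
- reactions considered so far: second substrate + free catalyst <-> catalyst intermediate B; partner + catalyst intermediate A -> free catalyst + target; target + free catalyst <-> isomer of the product + free catalyst; partner + catalyst intermediate B -> free catalyst + second product; starting material + free catalyst <-> catalyst intermediate A; gas <-> partner
- "hardly changes" means that all values lie within two and a half points (for a concentration: within two and a half percent of the largest)

- share of target in all that became target or isomer of the product for dawn, autumn, spring, winter, in this order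
- how the row runs (falls, then rises / falls all the way / rises all the way / hardly changes / rises, then falls)

Run it slowly. In the first instants free catalyst meets both substrates, partner starts to arrive, and target shows early: the south run holds 1.4% at 0.250 h. In the middle target climbs steadily, to 30.1% at 5.00 h in the south run. Going from the south-east to the south run raises the catalyst by a factor 10.6 and that reading by a factor 8.60, so treat the rate of target as proportional to the catalyst charge. Isomer of the product still sits near the scatter in the south run, 0.7% against 0.5 percentage points, but it is made from target, so watch it towards the end.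

Now divide the rate of isomer, proportional to [free catalyst][target], by the rate of target. Time drops out. With the free share of the catalyst and the rate of target per unit of catalyst held fixed, the charge drops out too, and [isomer] goes as the square of [target]. Call the isomer tax 0.0773 the ratio of [isomer] to [target] squared, both as fractions of the starting material charged, here read from the last south reading. The selectivity is then one over one plus the tax times [target].

Scale the south target with time and catalyst to 10 h: 9.76% for dawn and 81.4% for winter. My reckoning gives shares of 99.3% and 94.1%, loosely, since the tax rests on a single noisy reading.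

The forecast gives 99.4%, 98.7%, 97.4% and 94.5%, so that the row falls all the way, on the grounds that “The isomer scales with catalyst squared”. My shares stand below the forecast's by 0.10 points for dawn and 0.40 points for winter.

The flask gives 99.7%, 99.2%, 98.0% and 94.9%: the row falls all the way.

    second substrate + free catalyst ⇌ catalyst intermediate B (K = 2.20 L mol⁻¹, k = 0.0534 L mol⁻¹ s⁻¹)
    partner + catalyst intermediate A → free catalyst + target (k = 0.221 L mol⁻¹ s⁻¹)
    target + free catalyst ⇌ isomer of the product + free catalyst, rate k3*[free catalyst]*[target] forward; the back reaction follows from the equilibrium constant (K = 0.870, k = 7.10 × 10⁻⁵ L mol⁻¹ s⁻¹)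
    partner + catalyst intermediate B → free catalyst + second product (k = 0.0118 L mol⁻¹ s⁻¹)
    starting material + free catalyst ⇌ catalyst intermediate A (K = 2.30 L mol⁻¹, k = 0.00110 L mol⁻¹ s⁻¹)
    gas ⇌ partner, rate k6*(csat - [partner]) (kL = 7.39 × 10⁻⁴ s⁻¹)

Winter holds 70.9% target at 10.0 h, and the tax on that amount gives a share of 94.8% against 94.9%. On the 9.65% target of dawn it gives 99.3% against 99.7%. The tax standing in winter is 0.0763, with free catalyst at 97.6%, and in dawn it is 0.0350, with free catalyst at 48.8%.

All runs were computed with constants of no real substance; the scatter is artificial.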